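**Plan**
Retrosynthesis: cut the sulfate S–O bond at O4' (made last), then O1–C8a of ring C, then C3–C4 (aldol addition followed by oxidation), C2–C1' (aryllithium on a Weinreb amide) and C4–C4a (formylation).
Enabling feature: O1 is an aryl ether oxygen on C8a of ring A, ortho to C4a, which carries the C4 carbonyl. A 1,3-diketone whose ring A has bromine on that ortho carbon can therefore close ring C by enolate O-arylation.
Ring A needs oxygen ortho and para to the acyl carbon (future C5 and C7) and bromine at the second ortho position (future C8a). Formylation of 5-bromoresorcinol dibenzyl ether between Br and OBn gives exactly this pattern.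
Forward: the ring A aldehyde and the ring B α-benzyloxy ketone are made separately, joined by aldol addition and oxidised to the diketone. Ring C, the only ring formed, is closed with CuI; then the 4-methoxybenzyl group is removed, O4' is sulfated and the benzyl ethers are hydrogenolysed.
Stereochemistry: the target is achiral; the stereocentres of the aldol adduct and of the diketone are transient and are erased by oxidation and ring closure.
Key step: step 9

Assumption: the target is taken as the free hydrogen sulfate as drawn; because aryl hydrogen sulfates hydrolyse under their own acidity, the sulfate is carried as its sodium salt and protonated only in the last operation.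

**Route**

Step 1
Reactants: 1 5-bromoresorcinol
Product: 2 1,3-bis(benzyloxy)-5-bromobenzene
Conditions: BnBr (2.3 equiv), K2CO3, DMF, 60 °C
Reagents that add atoms: benzyl bromide, BrCc1ccccc1
Why: Williamson etherification of both phenoxides with benzyl bromide under carbonate is routine for resorcinols, the aryl bromide is inert to these conditions and no stereocentre is formed.

Step 2
Reactants: 2 1,3-bis(benzyloxy)-5-bromobenzene
Product: 4 2,4-bis(benzyloxy)-6-bromobenzaldehyde, via aryliminium chloride 3 (not isolated)
Conditions: POCl3, DMF, 0 → 80 °C; then ice/H2O, 0 °C → rt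
Reagents that add atoms: N,N-dimethylformamide, CN(C)C=O; water, O
Why: Vilsmeier–Haack formylation, in which the chloroiminium ion attacks one of the two equivalent positions ortho to one benzyloxy group and para to the other rather than the more crowded site between the two ethers (the outcome established for the dimethyl ether analogue), and hydrolysis of iminium salt 3 then releases the aldehyde with its carbon on the future C4a and the bromide on the future C8a, without forming a stereocentre.

Step 3
Reactants: 5 2-(benzyloxy)phenol
Product: 6 2-(benzyloxy)-4-bromophenol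
Conditions: NBS (1.0 equiv), MeCN, 0 °C
Reagents that add atoms: N-bromosuccinimide, O=C1CCC(=O)N1Br
Why: Electrophilic aromatic bromination is steered para to the free hydroxyl, the stronger donor of the catechol monoether, as is known for guaiacol-type phenols, any minor ortho isomer should be removable by chromatography and no stereocentre is formed.

Step 4
Reactants: 6 2-(benzyloxy)-4-bromophenol
Product: 7 2-(benzyloxy)-4-bromo-1-[(4-methoxybenzyl)oxy]benzene
Conditions: 4-methoxybenzyl chloride, K2CO3, DMF, rt
Reagents that add atoms: 4-methoxybenzyl chloride, COc1ccc(CCl)cc1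
Why: Williamson etherification of the phenoxide installs an ether that can later be removed oxidatively beside benzyl ethers and thereby marks the future O4', without forming a stereocentre.

Step 5
Reactants: 8 benzyloxyacetyl chloride
Product: 9 2-(benzyloxy)-N-methoxy-N-methylacetamide
Conditions: MeNH(OMe)·HCl, K2CO3, CH2Cl2/H2O, 0 °C → rt
Reagents that add atoms: N,O-dimethylhydroxylamine hydrochloride, CNOC.Cl
Why: Schotten–Baumann acylation of N,O-dimethylhydroxylamine by the acid chloride gives the Weinreb amide that supplies C2, C3 and O3 of the flavonol, without forming a stereocentre.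

Step 6
Reactants: 7 2-(benzyloxy)-4-bromo-1-[(4-methoxybenzyl)oxy]benzene; 9 2-(benzyloxy)-N-methoxy-N-methylacetamide
Product: 12 2-(benzyloxy)-1-{3-(benzyloxy)-4-[(4-methoxybenzyl)oxy]phenyl}ethan-1-one, via aryllithium 10 (not isolated), via lithium hemiaminal chelate 11 (not isolated)
Conditions: n-BuLi, THF, −78 °C; then 9, −78 → 0 °C; H2O quench
Reagents that add atoms: none
Why: Bromine–lithium exchange at −78 °C followed by Weinreb ketone synthesis forms the C2–C1' bond, because the five-membered lithium chelate 11 resists a second addition and collapses to the ketone only on aqueous quench, and no stereocentre remains in 12.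

Step 7
Reactants: 12 2-(benzyloxy)-1-{3-(benzyloxy)-4-[(4-methoxybenzyl)oxy]phenyl}ethan-1-one; 4 2,4-bis(benzyloxy)-6-bromobenzaldehyde
Product: 14 2-(benzyloxy)-3-[2,4-bis(benzyloxy)-6-bromophenyl]-1-{3-(benzyloxy)-4-[(4-methoxybenzyl)oxy]phenyl}-3-hydroxypropan-1-one, via lithium enolate 13 (not isolated)
Conditions: LiN(i-Pr)2, THF, −78 °C; then 4, −78 °C; AcOH quench at −78 °C
Reagents that add atoms: none
Why: Directed aldol addition of the preformed, chelated lithium enolate of the α-benzyloxy ketone to the non-enolisable aldehyde forms the C3–C4 bond while the aryl bromide is untouched by an enolate at −78 °C and the cold acidic quench suppresses retro-aldol, and the two new stereocentres arise through a closed six-membered transition state as a mixture of racemic diastereomers that needs no control because both centres are erased in steps 8 and 9.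

Step 8
Reactants: 14 2-(benzyloxy)-3-[2,4-bis(benzyloxy)-6-bromophenyl]-1-{3-(benzyloxy)-4-[(4-methoxybenzyl)oxy]phenyl}-3-hydroxypropan-1-one
Product: 15 2-(benzyloxy)-1-[2,4-bis(benzyloxy)-6-bromophenyl]-3-{3-(benzyloxy)-4-[(4-methoxybenzyl)oxy]phenyl}propane-1,3-dione
Conditions: Dess–Martin periodinane, CH2Cl2, 0 °C → rt
Reagents that add atoms: none
Why: Dess–Martin oxidation of a β-hydroxy ketone to the 1,3-diketone is standard and mild enough to spare the benzyl and 4-methoxybenzyl ethers and the aryl bromide, the carbinol centre is destroyed and the remaining chain centre is racemic and enolisable.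

Step 9
Reactants: 15 2-(benzyloxy)-1-[2,4-bis(benzyloxy)-6-bromophenyl]-3-{3-(benzyloxy)-4-[(4-methoxybenzyl)oxy]phenyl}propane-1,3-dione
Product: 16 3,5,7-tris(benzyloxy)-2-{3-(benzyloxy)-4-[(4-methoxybenzyl)oxy]phenyl}-4H-chromen-4-one
Conditions: CuI (20 mol %), 1,10-phenanthroline (40 mol %), K2CO3 (2.0 equiv), dry DMF, 100 °C, under argon
Reagents that add atoms: none
Why: Carbonate converts the diketone into its potassium enolate, which binds monovalent copper through oxygen; oxidative addition of the ring A C–Br bond ortho to the aroyl carbonyl gives a trivalent copper aryl enolate that reductively eliminates the O1–C8a bond. The closest known reaction type is the Ullmann-type, CuI-catalysed intramolecular O-arylation of 1-(2-haloaryl)-1,3-diketones to flavones. Ring C closes in a six-membered mode, formally a 6-exo attack of the enolate oxygen on the ipso carbon through a seven-membered copper chelate, and the closure is driven by formation of the aromatic pyranone. No stereocentre is created, since the racemic chain carbon becomes the sp2 carbon C3, already carrying its benzyloxy group at the flavonol oxidation level. The step needs O-arylation over C-arylation and the ring B carbonyl oxygen as nucleophile, and ring size secures both, because only that oxygen reaches C8a in a six-membered ring whereas the central carbon or the ring A carbonyl oxygen would have to close a four-membered ring, so the ring A carbonyl becomes C4=O. The bromide is the only aryl halide present, the benzyl and 4-methoxybenzyl ethers tolerate carbonate in DMF, and exclusion of water limits retro-Claisen cleavage.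

Step 10
Reactants: 16 3,5,7-tris(benzyloxy)-2-{3-(benzyloxy)-4-[(4-methoxybenzyl)oxy]phenyl}-4H-chromen-4-one
Product: 17 3,5,7-tris(benzyloxy)-2-[3-(benzyloxy)-4-hydroxyphenyl]-4H-chromen-4-one
Conditions: DDQ (1.5 equiv), CH2Cl2/pH 7 phosphate buffer (10:1), 0 °C → rt
Reagents that add atoms: none
Why: Oxidative cleavage of the 4-methoxybenzyl ether by DDQ (hydride abstraction to the oxocarbenium ion, then hydrolysis) is selective over the less electron-rich benzyl ethers and the buffered medium protects the acid-sensitive 5-O-benzyl group, so only the 4'-hydroxyl should be freed and no stereocentre is involved.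

Step 11
Reactants: 17 3,5,7-tris(benzyloxy)-2-[3-(benzyloxy)-4-hydroxyphenyl]-4H-chromen-4-one
Product: 18 sodium 2-(benzyloxy)-4-[3,5,7-tris(benzyloxy)-4-oxo-4H-chromen-2-yl]phenyl sulfate
Conditions: SO3·pyridine (5 equiv), pyridine, 50 °C; then aq NaHCO3
Reagents that add atoms: sulfur trioxide–pyridine complex, O=S(=O)([O-])[n+]1ccccc1; sodium hydrogencarbonate, [Na+].OC([O-])=O
Why: O-sulfation of a phenol with the SO3·pyridine complex is the standard route to aryl sulfate monoesters, the 4'-hydroxyl is the only free hydroxyl in 17 so no regiochemical question arises, and cation exchange with NaHCO3 removes pyridine, which would retard the later hydrogenolysis, and gives the stable sodium salt.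

Step 12
Reactants: 18 sodium 2-(benzyloxy)-4-[3,5,7-tris(benzyloxy)-4-oxo-4H-chromen-2-yl]phenyl sulfate
Product: 20 2-hydroxy-4-(3,5,7-trihydroxy-4-oxo-4H-chromen-2-yl)phenyl hydrogen sulfate (quercetin 4'-O-sulfate), via sodium quercetin 4'-sulfate 19 (not isolated)
Conditions: H2 (1 atm), 10% Pd/C, THF/MeOH/H2O, rt; filter; then HCl (1.0 equiv), H2O, 0 °C; C18 desalting, freeze-drying
Reagents that add atoms: none
Why: Catalytic hydrogenolysis of the four benzyl aryl ethers over Pd/C should leave the aryl sulfate monoester and the chromone C2=C3 bond intact, as is general for benzylated flavonoid sulfates, and protonation of the sodium salt with exactly one equivalent of cold HCl gives the achiral hydrogen sulfate.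

**Compound list**

1 | 5-bromoresorcinol (5-bromobenzene-1,3-diol) | Oc1cc(O)cc(Br)c1 | starting material
2 | 1,3-bis(benzyloxy)-5-bromobenzene | Brc1cc(OCc2ccccc2)cc(OCc2ccccc2)c1 | intermediate
3 | N-{[2,4-bis(benzyloxy)-6-bromophenyl]methylidene}-N-methylmethanaminium chloride (aryliminium chloride, not isolated) | C[N+](C)=Cc1c(Br)cc(OCc2ccccc2)cc1OCc1ccccc1.[Cl-] | intermediate
4 | 2,4-bis(benzyloxy)-6-bromobenzaldehyde | O=Cc1c(Br)cc(OCc2ccccc2)cc1OCc1ccccc1 | intermediate
5 | 2-(benzyloxy)phenol | Oc1ccccc1OCc1ccccc1 | starting material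
6 | 2-(benzyloxy)-4-bromophenol | Oc1ccc(Br)cc1OCc1ccccc1 | intermediate
7 | 2-(benzyloxy)-4-bromo-1-[(4-methoxybenzyl)oxy]benzene | COc1ccc(COc2ccc(Br)cc2OCc2ccccc2)cc1 | intermediate
8 | benzyloxyacetyl chloride | O=C(Cl)COCc1ccccc1 | starting material
9 | 2-(benzyloxy)-N-methoxy-N-methylacetamide | CON(C)C(=O)COCc1ccccc1 | intermediate
10 | {3-(benzyloxy)-4-[(4-methoxybenzyl)oxy]phenyl}lithium (aryllithium, not isolated) | [Li]c1ccc(OCc2ccc(OC)cc2)c(OCc2ccccc2)c1 | intermediate
11 | lithium 2-(benzyloxy)-1-{3-(benzyloxy)-4-[(4-methoxybenzyl)oxy]phenyl}-1-[methoxy(methyl)amino]ethan-1-olate (racemic hemiaminal chelate, not isolated) | [Li]OC(COCc1ccccc1)(N(C)OC)c1ccc(OCc2ccc(OC)cc2)c(OCc2ccccc2)c1 | intermediate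
12 | 2-(benzyloxy)-1-{3-(benzyloxy)-4-[(4-methoxybenzyl)oxy]phenyl}ethan-1-one | O=C(COCc1ccccc1)c1ccc(OCc2ccc(OC)cc2)c(OCc2ccccc2)c1 | intermediate
13 | lithium (Z)-2-(benzyloxy)-1-{3-(benzyloxy)-4-[(4-methoxybenzyl)oxy]phenyl}ethen-1-olate (chelated enolate, Z geometry expected, not isolated) | [Li]O/C(=C\OCc1ccccc1)c1ccc(OCc2ccc(OC)cc2)c(OCc2ccccc2)c1 | intermediate
14 | 2-(benzyloxy)-3-[2,4-bis(benzyloxy)-6-bromophenyl]-1-{3-(benzyloxy)-4-[(4-methoxybenzyl)oxy]phenyl}-3-hydroxypropan-1-one (mixture of racemic diastereomers) | OC(c1c(Br)cc(OCc2ccccc2)cc1OCc1ccccc1)C(OCc1ccccc1)C(=O)c1ccc(OCc2ccc(OC)cc2)c(OCc2ccccc2)c1 | intermediate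
15 | 2-(benzyloxy)-1-[2,4-bis(benzyloxy)-6-bromophenyl]-3-{3-(benzyloxy)-4-[(4-methoxybenzyl)oxy]phenyl}propane-1,3-dione (racemic, enolisable) | O=C(c1c(Br)cc(OCc2ccccc2)cc1OCc1ccccc1)C(OCc1ccccc1)C(=O)c1ccc(OCc2ccc(OC)cc2)c(OCc2ccccc2)c1 | intermediate
16 | 3,5,7-tris(benzyloxy)-2-{3-(benzyloxy)-4-[(4-methoxybenzyl)oxy]phenyl}-4H-chromen-4-one | O=c1c(OCc2ccccc2)c(-c2ccc(OCc3ccc(OC)cc3)c(OCc3ccccc3)c2)oc2cc(OCc3ccccc3)cc(OCc3ccccc3)c12 | intermediate
17 | 3,5,7-tris(benzyloxy)-2-[3-(benzyloxy)-4-hydroxyphenyl]-4H-chromen-4-one | O=c1c(OCc2ccccc2)c(-c2ccc(O)c(OCc3ccccc3)c2)oc2cc(OCc3ccccc3)cc(OCc3ccccc3)c12 | intermediate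
18 | sodium 2-(benzyloxy)-4-[3,5,7-tris(benzyloxy)-4-oxo-4H-chromen-2-yl]phenyl sulfate | O=c1c(OCc2ccccc2)c(-c2ccc(OS(=O)(=O)[O-])c(OCc3ccccc3)c2)oc2cc(OCc3ccccc3)cc(OCc3ccccc3)c12.[Na+] | intermediate
19 | sodium 2-hydroxy-4-(3,5,7-trihydroxy-4-oxo-4H-chromen-2-yl)phenyl sulfate (sodium quercetin 4'-sulfate, not isolated) | O=c1c(O)c(-c2ccc(OS(=O)(=O)[O-])c(O)c2)oc2cc(O)cc(O)c12.[Na+] | intermediate
20 | 2-hydroxy-4-(3,5,7-trihydroxy-4-oxo-4H-chromen-2-yl)phenyl hydrogen sulfate (quercetin 4'-O-sulfate) | O=c1c(O)c(-c2ccc(OS(=O)(=O)O)c(O)c2)oc2cc(O)cc(O)c12 | target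

**Step count**
Total: 12 steps.
Longest linear sequence: 9 steps (steps 3, 4, 6, 7, 8, 9, 10, 11, 12, from 2-(benzyloxy)phenol 5).

**Steps most likely to fail, with fallbacks**

Step 9. The risks are sluggish activation of the C–Br bond at copper, carbonate-induced retro-Claisen cleavage of the α-benzyloxy diketone, and protodebromination at 100 °C. The fallback leaves copper chemistry and makes the same O1–C8a bond by a zerovalent palladium cross-coupling cycle (Buchwald–Hartwig-type etherification of the enolate oxygen). It would use Pd2(dba)3, 2-di-tert-butylphosphino-2',4',6'-triisopropylbiphenyl and K3PO4 in toluene at 80 °C, where oxidative addition is fast and the weaker base and lower temperature spare the diketone. It sets out from 15 and comes back at 16; no new compound arises on this path (F0).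

Step 12. The risks are loss of the sulfate ester by acid-catalysed hydrolysis once the free hydrogen sulfate is generated, and stalling of the fourfold debenzylation on the ionic, poorly soluble substrate. The fallback carries the sulfate through the hydrogenolysis as a neutral diester. Setting out from phenol 17, deprotonation with NaN(SiMe3)2 in THF at −78 °C and reaction with neopentyl chlorosulfate would give 2-(benzyloxy)-4-[3,5,7-tris(benzyloxy)-4-oxo-4H-chromen-2-yl]phenyl neopentyl sulfate F1. Hydrogenolysis (H2, Pd/C, THF/MeOH) would give 2-hydroxy-4-(3,5,7-trihydroxy-4-oxo-4H-chromen-2-yl)phenyl neopentyl sulfate F2. Dealkylation at the neopentyl carbon with NaN3 in DMF at 70 °C would then release the sodium sulfate, which is where the path comes back to the route, at 19. Compound 19 is protonated as in step 12 or stored as the salt.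

Step 7. The risks are incomplete addition of the enolate to the hindered, electron-rich aldehyde and reversal of the aldol on work-up or during the oxidation. The fallback replaces aldol addition and oxidation by a Claisen-type C-acylation. Setting out from aldehyde 4, Pinnick oxidation (NaClO2, NaH2PO4, 2-methyl-2-butene, t-BuOH/H2O) would give 2,4-bis(benzyloxy)-6-bromobenzoic acid F3. Oxalyl chloride with catalytic DMF in CH2Cl2 would give 2,4-bis(benzyloxy)-6-bromobenzoyl chloride F4. Acylation of ketone 12 under soft enolisation (MgBr2·OEt2, i-Pr2NEt, CH2Cl2) would then deliver the diketone directly, coming back to the route at 15.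

**Further compounds**
F0 | step 9 | none | none
F1 | step 12 | 2-(benzyloxy)-4-[3,5,7-tris(benzyloxy)-4-oxo-4H-chromen-2-yl]phenyl neopentyl sulfate | O=c1c(OCc2ccccc2)c(-c2ccc(OS(=O)(=O)OCC(C)(C)C)c(OCc3ccccc3)c2)oc2cc(OCc3ccccc3)cc(OCc3ccccc3)c12
F2 | step 12 | 2-hydroxy-4-(3,5,7-trihydroxy-4-oxo-4H-chromen-2-yl)phenyl neopentyl sulfate | O=c1c(O)c(-c2ccc(OS(=O)(=O)OCC(C)(C)C)c(O)c2)oc2cc(O)cc(O)c12
F3 | step 7 | 2,4-bis(benzyloxy)-6-bromobenzoic acid | O=C(O)c1c(Br)cc(OCc2ccccc2)cc1OCc1ccccc1
F4 | step 7 | 2,4-bis(benzyloxy)-6-bromobenzoyl chloride | O=C(Cl)c1c(Br)cc(OCc2ccccc2)cc1OCc1ccccc1
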